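## The problem

The target is a C37 norcarotenoid. A (Z)-γ-ylidenebutenolide sits in the middle of the chromophore. Its α-carbon carries an (E)-vinyl link (C7=C8) to ring A, a 1,2,4-trihydroxy-2,6,6-trimethylcyclohexane. Ring A is numbered here from C1 (gem-dimethyl carbon) through C3 (secondary carbinol) and C5 (methyl carbinol) to C6 (carbinol bearing C7). The γ-ylidene carbon starts an all-E tetraene that ends in an enyne on ring B, a (4R)-4-hydroxy-2,6,6-trimethylcyclohexenyl group.

Four stereocentres must be set: C3' in ring B, which is isolated, and C3 (S), C5 (R) and C6 (R) in ring A. The two secondary carbinols have the same spatial sense, so one chiral building block can serve both rings. In ring A, C3 can direct an oxidant to the neighbouring C4=C5 position of an unsaturated precursor and so control C5, and C5 can control C6; C3 cannot reach C6 directly.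

C6 is the hard centre. It is fully substituted, lies between the quaternary C1 and the tertiary carbinol C5, and its oxygen is trans to the C5 oxygen. An external nucleophile adding to a C6 ketone would enter opposite the axial C5 oxygen and the axial C1 methyl group and give the wrong epimer.

The ylidenebutenolide does not tolerate base, nucleophiles or light; the polyenyne is sensitive to acid, oxygen and iodine-type isomerisation, above all at the double bond next to the alkyne; and the tertiary allylic C6 alcohol ionises under acid. The last steps must therefore be neutral and should not include deprotection of the complete chromophore.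

The feature that opens the route is that C7 on C6 is cis to the C5 oxygen. In the chair with the C3 oxygen equatorial, the C5 oxygen is axial and stands beside the C6 carbonyl carbon, so it can carry the alkynyl nucleophile to that carbon.

## Retrosynthesis

**31 to 14 and 30.** The bond between the lactone α-carbon and C8 is cut (Stille coupling). This joins a C11 alkenylstannane 14 and a C26 bromo ylidenebutenolide 30 under neutral conditions, both without protecting groups, so the coupling product is the target itself. Cutting the exocyclic double bond last instead would expose all three ring A hydroxyls to a silyl triflate and an amidine base. The forward reaction must retain the E and Z geometries and tolerate four free hydroxyls and the lactone.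

**14 to 13.** The C8–Sn and C7–H bonds are removed, leading to the ethynyl triol 13. The forward hydrostannylation must place tin on the terminal carbon by syn addition; the fully substituted propargylic carbon should ensure this.

**13 to 11 (through 12).** The C6–C7 bond is cut. The alkynyl group is placed on a silicon bound to the C5 oxygen of ketone 11, so that it is delivered within the molecule to the face syn to that oxygen. The intermolecular addition of an acetylide to 6 would attack the opposite, open face. Hydrolysis of a 5,6-epoxide is kept as the fallback because it risks ionisation at C6. Precursor 11 has only two stereocentres and a non-enolisable ketone. The forward step must make the tether outcompete any intermolecular transfer.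

**11 to 6 and 10; 10 to 7 and 8.** The O–Si bond of the tether is cut to the hydroxy ketone 6 and the chlorosilane 10, and the Si–C(sp) bond of 10 to the silylacetylene 7 and dichlorodimethylsilane 8. The triisopropylsilyl cap on the alkyne is chosen so that fluoride activates only the tether silicon.

**6 to 5, 4 and 3.** The C5–O bond and a C4–H bond are removed, leading to enone 3. Oxygen is added by nucleophilic epoxidation anti to the neighbouring C3 silyloxy group, hydride opens the epoxide at C4, and the C6 carbinol is re-oxidised. An enolate oxidation of a saturated ring ketone would have to add oxygen on the face of the pseudoaxial C1 methyl group; the epoxide route lets the C3 centre decide instead. Enone 3 has a single stereocentre.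

**3 to 2 to 1.** The silyl ether is removed and the carbinol C–H bond is cut, leading to ketoisophorone 1. The forward reduction must be enantioselective and touch only the unhindered carbonyl.

**30 to 29, then to 25 and 26 (through 27 and 28).** After removal of the ring B silyl ether, the exocyclic double bond at the lactone γ-carbon is cut (vinylogous aldol condensation) to the C22 aldehyde 25 and 3-bromofuran-2(5H)-one 26. The bromine blocks the α-carbon during the aldol step and is later the handle for the Stille coupling. The forward reaction must attack through the γ-carbon and give the Z ylidene.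

**25 to 22 and 23 (through 24); 22 to 21; 21 to 19 and 20; 19 to 18.** The chain is cut at the α-methyl enal double bond (Wittig reaction with 23) and at the next-but-one double bond (Horner–Wadsworth–Emmons reaction with 20). Both reagents are stabilised and E-selective. Semi-stabilised phosphonium ylides would give E/Z mixtures whose iodine isomerisation would also scramble the double bond next to the alkyne.

**18 to 16 and 17; 16 to 3 (through 15).** The C(sp2)–C(sp) bond is cut (Sonogashira coupling) to enol triflate 16 and the commercial (E)-enynol 17, which brings the E double bond next to the alkyne. Triflate 16 comes from enone 3 by conjugate reduction and enolate trapping, so 3 serves both rings.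

## Roads not taken

**Alternative 1:** The C3–O and C6–O bonds of ring A are cut together. In the forward direction singlet oxygen adds across the ring diene of the cyclohexadienyl alkyne A2 to give the bridged endoperoxide A1.

- Merits: one known cycloaddition places the C6 oxygen on a carbon that already carries the alkyne and sets the cis relation of the C3 and C6 oxygens. No nucleophile has to be added to a hindered ketone. In this respect it is better precedented than the key step chosen here.
- Weak points: A1 is formed as the racemate, so a resolution is needed. The C5 hydroxyl is still missing after the O–O bond is cleaved. It must be introduced at C5 and not C4, on the face opposite to both existing hydroxyls, whereas hydroxyl-directed oxidants go to the other face. The ene reaction at the allylic methyl group competes with the cycloaddition.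
- Comparison: the chosen plan sets against this a single enantiomer from one catalytic reduction and a defined directing element for every oxygen, at the price of one unproven step.

**Alternative 2:** The lactone is cut at the bond between its carbonyl carbon and the α-carbon and at the acyl C–O bond. In the forward direction zerovalent palladium inserts into the carbon–iodine bond of the (Z)-iodo dienone A4, carbon monoxide inserts, and the enol oxygen closes the ring to give the ylidenebutenolide A3.

- Merits: the lactone and its exocyclic double bond are made in one step from carbon monoxide, without tin and without an aldol condensation. At the lactone itself this is more direct than the chosen plan.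
- Weak points: A4 already contains ring A with its C6 centre, so the central stereochemical problem is not addressed. The Z geometry of a β-iodo enone is labile. The enolisation must go to the methylene side and give the Z ylidene. A3 is only a C22 half, so the polyenyne arm would have to be grown on a base-sensitive ylidenebutenolide.
- Comparison: the chosen plan builds the polyene before the lactone exists and joins two finished halves last.

**Alternative 3:** The exocyclic double bond of the lactone is cut last. In the forward direction soft enolisation of the ring A butenolide A6 with a silyl triflate makes its γ-carbon nucleophilic; it adds to aldehyde 25, and DBU eliminates silanol to give the persilylated target A5.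

- Merits: this is the same reaction type as step 16 of the chosen route and equally well precedented. It joins the two largest fragments in the last carbon–carbon bond formation and leaves no tin step at the end, so it is at least as convergent.
- Weak points: the hindered tertiary hydroxyls of ring A must be silylated, and the tertiary allylic silyl ether at C6 must survive a silyl triflate and DBU. Any E/Z mixture at the ylidene would have to be separated at the C37 stage. Four silyl ethers must then be removed from the complete chromophore.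
- Comparison: the chosen plan runs the condensation on the simpler aldehyde and ends with a stereoretentive coupling of unprotected partners. It pays for this with an organotin reagent in the last step.

Key step: step 8

Remark on the chemistry: 17, 20, 23 and 26 are taken as purchasable building blocks, and the secondary carbinol created in step 4 is carried as an epimer mixture because step 5 removes that centre.

## Route

Step 1
Reactants: 1 ketoisophorone
Product: 2 (4S)-4-hydroxy-2,6,6-trimethylcyclohex-2-en-1-one
Conditions: RuCl[(S,S)-TsDPEN](p-cymene) (1 mol %), HCO2H/Et3N (5:2), CH2Cl2, 25 °C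
Reagents that add atoms: none
Why: Noyori asymmetric transfer hydrogenation; the unhindered conjugated carbonyl is reduced and the carbonyl next to the quaternary carbon is left. The (S,S) ligand should give the (S) carbinol by the same facial sense as for aryl and alkenyl alkyl ketones; this centre becomes C3 of ring A and C3' of ring B.

Step 2
Reactants: 2 (4S)-4-hydroxy-2,6,6-trimethylcyclohex-2-en-1-one
Product: 3 (4S)-4-[(tert-butyldimethylsilyl)oxy]-2,6,6-trimethylcyclohex-2-en-1-one
Conditions: TBSCl, imidazole, DMF, 25 °C
Reagents that add atoms: tert-butyldimethylsilyl chloride, CC(C)(C)[Si](C)(C)Cl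
Why: Standard silylation of a secondary alcohol; the silyl ether directs the epoxidation and survives the hydride, base and palladium steps of both branches.

Step 3
Reactants: 3 (4S)-4-[(tert-butyldimethylsilyl)oxy]-2,6,6-trimethylcyclohex-2-en-1-one
Product: 4 (1R,5S,6R)-5-[(tert-butyldimethylsilyl)oxy]-1,3,3-trimethyl-7-oxabicyclo[4.1.0]heptan-2-one
Conditions: H2O2 (30 % aq), NaOH (0.3 equiv), MeOH, 0 °C
Reagents that add atoms: hydrogen peroxide, OO
Why: Weitz–Scheffer nucleophilic epoxidation of an enone; hydroperoxide adds to the β-carbon anti to the neighbouring silyloxy group and the epoxide closes on that face. This sets C5 (R) with its oxygen trans to the C3 oxygen.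

Step 4
Reactants: 4 (1R,5S,6R)-5-[(tert-butyldimethylsilyl)oxy]-1,3,3-trimethyl-7-oxabicyclo[4.1.0]heptan-2-one
Product: 5 (2R,4S)-4-[(tert-butyldimethylsilyl)oxy]-2,6,6-trimethylcyclohexane-1,2-diol (both C1 epimers)
Conditions: LiEt3BH (3.5 equiv), THF, 0 °C to 25 °C
Reagents that add atoms: none
Why: Hydride reduction of the ketone and SN2 opening of the trisubstituted epoxide at its secondary carbon, a trans-diaxial opening into the chair with the silyloxy group equatorial. The tertiary C5–O bond is untouched, and the new secondary carbinol is removed in step 5.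

Step 5
Reactants: 5 (2R,4S)-4-[(tert-butyldimethylsilyl)oxy]-2,6,6-trimethylcyclohexane-1,2-diol
Product: 6 (2R,4S)-4-[(tert-butyldimethylsilyl)oxy]-2-hydroxy-2,6,6-trimethylcyclohexan-1-one
Conditions: IBX (2 equiv), EtOAc, 75 °C
Reagents that add atoms: none
Why: IBX oxidation of the secondary alcohol of a 1,2-diol to the α-hydroxy ketone without C–C cleavage. The tertiary alcohol cannot be oxidised and the ketone has no α-hydrogen, so nothing can epimerise.

Step 6
Reactants: 7 ethynyltri(propan-2-yl)silane; 8 dichlorodimethylsilane
Product: 10 chloro(dimethyl){[tri(propan-2-yl)silyl]ethynyl}silane, via lithium [tri(propan-2-yl)silyl]acetylide 9 (not isolated)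
Conditions: n-BuLi, THF, −78 °C; then inverse addition to 8 (3 equiv), THF, −78 °C to 25 °C; distillation
Reagents that add atoms: none
Why: Deprotonation of a terminal alkyne and substitution at silicon; inverse addition to excess dichlorosilane suppresses the bis(alkynyl)silane.

Step 7
Reactants: 6 (2R,4S)-4-[(tert-butyldimethylsilyl)oxy]-2-hydroxy-2,6,6-trimethylcyclohexan-1-one; 10 chloro(dimethyl){[tri(propan-2-yl)silyl]ethynyl}silane
Product: 11 (2R,4S)-4-[(tert-butyldimethylsilyl)oxy]-2-[(dimethyl{[tri(propan-2-yl)silyl]ethynyl}silyl)oxy]-2,6,6-trimethylcyclohexan-1-one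
Conditions: imidazole, DMAP (cat.), CH2Cl2, 0 °C to 25 °C
Reagents that add atoms: none
Why: O-Silylation of a tertiary alcohol with a chlorosilane that is as small at silicon as chlorotrimethylsilane; no stereocentre is touched and the ketone cannot enolise.

Step 8
Reactants: 11 (2R,4S)-4-[(tert-butyldimethylsilyl)oxy]-2-[(dimethyl{[tri(propan-2-yl)silyl]ethynyl}silyl)oxy]-2,6,6-trimethylcyclohexan-1-one
Product: 13 (1S,2R,4S)-1-ethynyl-2,6,6-trimethylcyclohexane-1,2,4-triol, via O-fluorodimethylsilyl alkynyl carbinol 12 (not isolated)
Conditions: Bu4N[Ph3SiF2] (0.2 equiv), THF (0.01 M), −20 °C to 25 °C; then Bu4NF (5 equiv), THF, 25 °C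
Reagents that add atoms: none
Why: Proposed new method: fluoride from Bu4N[Ph3SiF2] adds to the tether silicon, the only silicon that bears an oxygen and two methyl groups (the triisopropylsilyl cap and the tert-butyldimethylsilyl ether are hindered and less Lewis acidic), and the pentacoordinate silicate passes its alkynyl ligand to the C6 carbonyl carbon through a five-membered cyclic transition state (C6, C5, O, Si, alkynyl carbon). The closest known reaction types are the fluoride- or alkoxide-catalysed intermolecular addition of alkynylsilanes to ketones and the silicon-tethered intramolecular transfer of allyl or hydride to oxygenated ketones; alkynyl transfer through such a tether is the unproven part. No ring of the target is closed; the only ring is the transient five-membered array of the transition state, and the tether is cleaved in the same flask. In the chair with the C3 silyloxy group equatorial the C5 oxygen is axial and stands beside the carbonyl carbon, so the alkynyl group can only reach the face syn to that oxygen; the C5 centre thus fixes C6 (S in the alkyne series, R in the target). The alkoxide formed, or fluoride passed on from it, should activate the next tether, so a substoichiometric amount of fluoride should suffice. The step needs intramolecular transfer to beat intermolecular transfer, which would enter anti to the axial oxygen and give the cis diol; high dilution, the non-enolisable ketone and the fluoride-inert cap on the alkyne are meant to secure this. Excess Bu4NF then removes the tether, the alkyne cap and the C3 silyl ether.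

Step 9
Reactants: 13 (1S,2R,4S)-1-ethynyl-2,6,6-trimethylcyclohexane-1,2,4-triol
Product: 14 (1R,2R,4S)-2,6,6-trimethyl-1-[(E)-2-(tributylstannyl)ethenyl]cyclohexane-1,2,4-triol
Conditions: Bu3SnH, PdCl2(PPh3)2 (2 mol %), THF, 0 °C
Reagents that add atoms: tributyltin hydride, CCCC[SnH](CCCC)CCCC
Why: Palladium-catalysed syn hydrostannylation of a terminal alkyne; with a fully substituted propargylic carbon, tin should go to the terminal carbon and give the (E)-alkenylstannane. Free hydroxyl groups are tolerated.

Step 10
Reactants: 3 (4S)-4-[(tert-butyldimethylsilyl)oxy]-2,6,6-trimethylcyclohex-2-en-1-one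
Product: 16 (4R)-4-[(tert-butyldimethylsilyl)oxy]-2,6,6-trimethylcyclohex-1-en-1-yl trifluoromethanesulfonate, via lithium enolate of the saturated ketone 15 (not isolated)
Conditions: LiBH(s-Bu)3, THF, −78 °C; then PhNTf2, −78 °C to 0 °C
Reagents that add atoms: N-phenylbis(trifluoromethanesulfonimide), O=S(=O)(N(c1ccccc1)S(=O)(=O)C(F)(F)F)C(F)(F)F
Why: Conjugate reduction of a β-unsubstituted enone by a hindered borohydride (the carbonyl is shielded by the quaternary carbon) gives the enolate regiospecifically, and O-sulfonylation traps it as the enol triflate. The carbinol centre is not involved; its descriptor changes only because the ring priorities change.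

Step 11
Reactants: 16 (4R)-4-[(tert-butyldimethylsilyl)oxy]-2,6,6-trimethylcyclohex-1-en-1-yl trifluoromethanesulfonate; 17 (2E)-3-methylpent-2-en-4-yn-1-ol
Product: 18 (2E)-5-{(4R)-4-[(tert-butyldimethylsilyl)oxy]-2,6,6-trimethylcyclohex-1-en-1-yl}-3-methylpent-2-en-4-yn-1-ol
Conditions: Pd(PPh3)4 (5 mol %), CuI (10 mol %), i-Pr2NH, THF, 45 °C
Reagents that add atoms: none
Why: Sonogashira coupling of an enol triflate with a terminal alkyne; the E double bond next to the alkyne comes with 17 and is not touched.

Step 12
Reactants: 18 (2E)-5-{(4R)-4-[(tert-butyldimethylsilyl)oxy]-2,6,6-trimethylcyclohex-1-en-1-yl}-3-methylpent-2-en-4-yn-1-ol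
Product: 19 (2E)-5-{(4R)-4-[(tert-butyldimethylsilyl)oxy]-2,6,6-trimethylcyclohex-1-en-1-yl}-3-methylpent-2-en-4-ynal
Conditions: MnO2, CH2Cl2, 25 °C
Reagents that add atoms: none
Why: Selective oxidation of an allylic alcohol with MnO2, which should not isomerise the double bond.

Step 13
Reactants: 19 (2E)-5-{(4R)-4-[(tert-butyldimethylsilyl)oxy]-2,6,6-trimethylcyclohex-1-en-1-yl}-3-methylpent-2-en-4-ynal; 20 ethyl (2E)-4-(diethoxyphosphoryl)but-2-enoate
Product: 21 ethyl (2E,4E,6E)-9-{(4R)-4-[(tert-butyldimethylsilyl)oxy]-2,6,6-trimethylcyclohex-1-en-1-yl}-7-methylnona-2,4,6-trien-8-ynoate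
Conditions: LiN(SiMe3)2, THF, −78 °C to 0 °C
Reagents that add atoms: none
Why: Horner–Wadsworth–Emmons olefination with a vinylogous stabilised phosphonate, which reacts at the carbon next to phosphorus and should give the new double bond with E geometry; the second E double bond comes with the reagent.

Step 14
Reactants: 21 ethyl (2E,4E,6E)-9-{(4R)-4-[(tert-butyldimethylsilyl)oxy]-2,6,6-trimethylcyclohex-1-en-1-yl}-7-methylnona-2,4,6-trien-8-ynoate
Product: 22 (2E,4E,6E)-9-{(4R)-4-[(tert-butyldimethylsilyl)oxy]-2,6,6-trimethylcyclohex-1-en-1-yl}-7-methylnona-2,4,6-trien-8-yn-1-ol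
Conditions: i-Bu2AlH, CH2Cl2, −78 °C
Reagents that add atoms: none
Why: 1,2-Reduction of a conjugated ester to the allylic alcohol at low temperature; the alkyne, the triene and the silyl ether are inert.

Step 15
Reactants: 22 (2E,4E,6E)-9-{(4R)-4-[(tert-butyldimethylsilyl)oxy]-2,6,6-trimethylcyclohex-1-en-1-yl}-7-methylnona-2,4,6-trien-8-yn-1-ol; 23 2-(triphenyl-λ5-phosphanylidene)propanal
Product: 25 (2E,4E,6E,8E)-11-{(4R)-4-[(tert-butyldimethylsilyl)oxy]-2,6,6-trimethylcyclohex-1-en-1-yl}-2,9-dimethylundeca-2,4,6,8-tetraen-10-ynal, via trienynal 24 (not isolated)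
Conditions: MnO2, CH2Cl2, 25 °C; filtration; then 23, toluene, 80 °C
Reagents that add atoms: none
Why: MnO2 oxidation of the allylic alcohol and Wittig reaction of the crude aldehyde with a stabilised α-methyl formyl ylide, which should give the (E) α-methyl enal. The product enal is less electrophilic than 24, so the chain should grow by one unit only.

Step 16
Reactants: 25 (2E,4E,6E,8E)-11-{(4R)-4-[(tert-butyldimethylsilyl)oxy]-2,6,6-trimethylcyclohex-1-en-1-yl}-2,9-dimethylundeca-2,4,6,8-tetraen-10-ynal; 26 3-bromofuran-2(5H)-one
Product: 29 (5Z)-3-bromo-5-[(2E,4E,6E,8E)-11-{(4R)-4-[(tert-butyldimethylsilyl)oxy]-2,6,6-trimethylcyclohex-1-en-1-yl}-2,9-dimethylundeca-2,4,6,8-tetraen-10-yn-1-ylidene]furan-2(5H)-one, via 3-bromo-2-silyloxyfuran 27 (not isolated), via silylated aldol adduct 28 (not isolated)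
Conditions: TBSOTf, i-Pr2NEt, CH2Cl2, −78 °C to 0 °C; then DBU, 0 °C to 25 °C
Reagents that add atoms: none
Why: Vinylogous Mukaiyama aldol addition of the silyloxyfuran formed in the flask, which attacks through its γ-carbon because bromine blocks the α-carbon, followed by base-induced E1cB loss of silanol. With the extended conjugation the (Z) ylidene should be the favoured product.

Step 17
Reactants: 29 (5Z)-3-bromo-5-[(2E,4E,6E,8E)-11-{(4R)-4-[(tert-butyldimethylsilyl)oxy]-2,6,6-trimethylcyclohex-1-en-1-yl}-2,9-dimethylundeca-2,4,6,8-tetraen-10-yn-1-ylidene]furan-2(5H)-one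
Product: 30 (5Z)-3-bromo-5-{(2E,4E,6E,8E)-11-[(4R)-4-hydroxy-2,6,6-trimethylcyclohex-1-en-1-yl]-2,9-dimethylundeca-2,4,6,8-tetraen-10-yn-1-ylidene}furan-2(5H)-one
Conditions: HF·pyridine, pyridine, THF, 0 °C to 25 °C
Reagents that add atoms: none
Why: Cleavage of a secondary silyl ether with buffered hydrogen fluoride, which should leave the lactone, the alkenyl bromide and the polyenyne untouched; no tertiary allylic alcohol is present at this stage.

Step 18
Reactants: 14 (1R,2R,4S)-2,6,6-trimethyl-1-[(E)-2-(tributylstannyl)ethenyl]cyclohexane-1,2,4-triol; 30 (5Z)-3-bromo-5-{(2E,4E,6E,8E)-11-[(4R)-4-hydroxy-2,6,6-trimethylcyclohex-1-en-1-yl]-2,9-dimethylundeca-2,4,6,8-tetraen-10-yn-1-ylidene}furan-2(5H)-one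
Product: 31 (5Z)-5-{(2E,4E,6E,8E)-11-[(4R)-4-hydroxy-2,6,6-trimethylcyclohex-1-en-1-yl]-2,9-dimethylundeca-2,4,6,8-tetraen-10-yn-1-ylidene}-3-{(E)-2-[(1R,2R,4S)-1,2,4-trihydroxy-2,6,6-trimethylcyclohexyl]ethenyl}furan-2(5H)-one
Conditions: Pd2(dba)3 (5 mol %), AsPh3 (40 mol %), NMP, 40 °C, dark
Reagents that add atoms: none
Why: Stille coupling of an alkenyl bromide with an alkenylstannane, with retention of geometry at both partners; the weakly bound arsine ligand allows a low temperature. Neither partner carries a protecting group, so the coupling product is the target.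

## Compound list

1 | ketoisophorone (2,6,6-trimethylcyclohex-2-ene-1,4-dione) | CC1=CC(=O)CC(C)(C)C1=O | starting material
2 | (4S)-4-hydroxy-2,6,6-trimethylcyclohex-2-en-1-one | O=C1C(C)(C)C[C@H](O)C=C1C | intermediate
3 | (4S)-4-[(tert-butyldimethylsilyl)oxy]-2,6,6-trimethylcyclohex-2-en-1-one | O=C1C(C)(C)C[C@H](O[Si](C)(C)C(C)(C)C)C=C1C | intermediate
4 | (1R,5S,6R)-5-[(tert-butyldimethylsilyl)oxy]-1,3,3-trimethyl-7-oxabicyclo[4.1.0]heptan-2-one | O=C1C(C)(C)C[C@H](O[Si](C)(C)C(C)(C)C)[C@H]2O[C@@]12C | intermediate
5 | (2R,4S)-4-[(tert-butyldimethylsilyl)oxy]-2,6,6-trimethylcyclohexane-1,2-diol, both epimers at C1 | OC1C(C)(C)C[C@H](O[Si](C)(C)C(C)(C)C)C[C@@]1(C)O | intermediate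
6 | (2R,4S)-4-[(tert-butyldimethylsilyl)oxy]-2-hydroxy-2,6,6-trimethylcyclohexan-1-one | O=C1C(C)(C)C[C@H](O[Si](C)(C)C(C)(C)C)C[C@@]1(C)O | intermediate
7 | ethynyltri(propan-2-yl)silane | C#C[Si](C(C)C)(C(C)C)C(C)C | starting material
8 | dichlorodimethylsilane | C[Si](C)(Cl)Cl | starting material
9 | lithium [tri(propan-2-yl)silyl]acetylide | [Li]C#C[Si](C(C)C)(C(C)C)C(C)C | intermediate (not isolated)
10 | chloro(dimethyl){[tri(propan-2-yl)silyl]ethynyl}silane | C[Si](C)(Cl)C#C[Si](C(C)C)(C(C)C)C(C)C | intermediate
11 | (2R,4S)-4-[(tert-butyldimethylsilyl)oxy]-2-[(dimethyl{[tri(propan-2-yl)silyl]ethynyl}silyl)oxy]-2,6,6-trimethylcyclohexan-1-one | O=C1C(C)(C)C[C@H](O[Si](C)(C)C(C)(C)C)C[C@@]1(C)O[Si](C)(C)C#C[Si](C(C)C)(C(C)C)C(C)C | intermediate (precursor of the key step)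
12 | (1S,2R,4S)-4-[(tert-butyldimethylsilyl)oxy]-2-[(fluorodimethylsilyl)oxy]-2,6,6-trimethyl-1-{[tri(propan-2-yl)silyl]ethynyl}cyclohexan-1-ol, drawn as the free alcohol; in the flask the C1 oxygen is an alkoxide or is bound to silicon | CC(C)[Si](C#C[C@@]1(O)C(C)(C)C[C@H](O[Si](C)(C)C(C)(C)C)C[C@@]1(C)O[Si](C)(C)F)(C(C)C)C(C)C | intermediate (not isolated)
13 | (1S,2R,4S)-1-ethynyl-2,6,6-trimethylcyclohexane-1,2,4-triol | C#C[C@@]1(O)C(C)(C)C[C@H](O)C[C@@]1(C)O | intermediate (product of the key step)
14 | (1R,2R,4S)-2,6,6-trimethyl-1-[(E)-2-(tributylstannyl)ethenyl]cyclohexane-1,2,4-triol | CCCC[Sn](CCCC)(CCCC)/C=C/[C@@]1(O)C(C)(C)C[C@H](O)C[C@@]1(C)O | intermediate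
15 | lithium (4R)-4-[(tert-butyldimethylsilyl)oxy]-2,6,6-trimethylcyclohex-1-en-1-olate | CC1=C(O[Li])C(C)(C)C[C@H](O[Si](C)(C)C(C)(C)C)C1 | intermediate (not isolated)
16 | (4R)-4-[(tert-butyldimethylsilyl)oxy]-2,6,6-trimethylcyclohex-1-en-1-yl trifluoromethanesulfonate | CC1=C(OS(=O)(=O)C(F)(F)F)C(C)(C)C[C@H](O[Si](C)(C)C(C)(C)C)C1 | intermediate
17 | (2E)-3-methylpent-2-en-4-yn-1-ol | C#C/C(C)=C/CO | starting material
18 | (2E)-5-{(4R)-4-[(tert-butyldimethylsilyl)oxy]-2,6,6-trimethylcyclohex-1-en-1-yl}-3-methylpent-2-en-4-yn-1-ol | CC1=C(C#C/C(C)=C/CO)C(C)(C)C[C@H](O[Si](C)(C)C(C)(C)C)C1 | intermediate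
19 | (2E)-5-{(4R)-4-[(tert-butyldimethylsilyl)oxy]-2,6,6-trimethylcyclohex-1-en-1-yl}-3-methylpent-2-en-4-ynal | CC1=C(C#C/C(C)=C/C=O)C(C)(C)C[C@H](O[Si](C)(C)C(C)(C)C)C1 | intermediate
20 | ethyl (2E)-4-(diethoxyphosphoryl)but-2-enoate | CCOC(=O)/C=C/CP(=O)(OCC)OCC | starting material
21 | ethyl (2E,4E,6E)-9-{(4R)-4-[(tert-butyldimethylsilyl)oxy]-2,6,6-trimethylcyclohex-1-en-1-yl}-7-methylnona-2,4,6-trien-8-ynoate | CC1=C(C#C/C(C)=C/C=C/C=C/C(=O)OCC)C(C)(C)C[C@H](O[Si](C)(C)C(C)(C)C)C1 | intermediate
22 | (2E,4E,6E)-9-{(4R)-4-[(tert-butyldimethylsilyl)oxy]-2,6,6-trimethylcyclohex-1-en-1-yl}-7-methylnona-2,4,6-trien-8-yn-1-ol | CC1=C(C#C/C(C)=C/C=C/C=C/CO)C(C)(C)C[C@H](O[Si](C)(C)C(C)(C)C)C1 | intermediate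
23 | 2-(triphenyl-λ5-phosphanylidene)propanal | CC(C=O)=P(c1ccccc1)(c1ccccc1)c1ccccc1 | starting material
24 | (2E,4E,6E)-9-{(4R)-4-[(tert-butyldimethylsilyl)oxy]-2,6,6-trimethylcyclohex-1-en-1-yl}-7-methylnona-2,4,6-trien-8-ynal | CC1=C(C#C/C(C)=C/C=C/C=C/C=O)C(C)(C)C[C@H](O[Si](C)(C)C(C)(C)C)C1 | intermediate (not isolated)
25 | (2E,4E,6E,8E)-11-{(4R)-4-[(tert-butyldimethylsilyl)oxy]-2,6,6-trimethylcyclohex-1-en-1-yl}-2,9-dimethylundeca-2,4,6,8-tetraen-10-ynal | CC1=C(C#C/C(C)=C/C=C/C=C/C=C(C)/C=O)C(C)(C)C[C@H](O[Si](C)(C)C(C)(C)C)C1 | intermediate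
26 | 3-bromofuran-2(5H)-one | O=C1OCC=C1Br | starting material
27 | 3-bromo-2-[(tert-butyldimethylsilyl)oxy]furan | CC(C)(C)[Si](C)(C)Oc1occc1Br | intermediate (not isolated)
28 | 3-bromo-5-[(2E,4E,6E,8E)-1-[(tert-butyldimethylsilyl)oxy]-11-{(4R)-4-[(tert-butyldimethylsilyl)oxy]-2,6,6-trimethylcyclohex-1-en-1-yl}-2,9-dimethylundeca-2,4,6,8-tetraen-10-yn-1-yl]furan-2(5H)-one, mixture of diastereomers at the two new centres | CC1=C(C#C/C(C)=C/C=C/C=C/C=C(C)/C(O[Si](C)(C)C(C)(C)C)C2OC(=O)C(Br)=C2)C(C)(C)C[C@H](O[Si](C)(C)C(C)(C)C)C1 | intermediate (not isolated)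
29 | (5Z)-3-bromo-5-[(2E,4E,6E,8E)-11-{(4R)-4-[(tert-butyldimethylsilyl)oxy]-2,6,6-trimethylcyclohex-1-en-1-yl}-2,9-dimethylundeca-2,4,6,8-tetraen-10-yn-1-ylidene]furan-2(5H)-one | CC1=C(C#C/C(C)=C/C=C/C=C/C=C(C)/C=C2C=C(Br)C(=O)O/2)C(C)(C)C[C@H](O[Si](C)(C)C(C)(C)C)C1 | intermediate
30 | (5Z)-3-bromo-5-{(2E,4E,6E,8E)-11-[(4R)-4-hydroxy-2,6,6-trimethylcyclohex-1-en-1-yl]-2,9-dimethylundeca-2,4,6,8-tetraen-10-yn-1-ylidene}furan-2(5H)-one | CC1=C(C#C/C(C)=C/C=C/C=C/C=C(C)/C=C2C=C(Br)C(=O)O/2)C(C)(C)C[C@H](O)C1 | intermediate
31 | (5Z)-5-{(2E,4E,6E,8E)-11-[(4R)-4-hydroxy-2,6,6-trimethylcyclohex-1-en-1-yl]-2,9-dimethylundeca-2,4,6,8-tetraen-10-yn-1-ylidene}-3-{(E)-2-[(1R,2R,4S)-1,2,4-trihydroxy-2,6,6-trimethylcyclohexyl]ethenyl}furan-2(5H)-one | CC1=C(C#C/C(C)=C/C=C/C=C/C=C(C)/C=C2C=C(/C=C/[C@@]3(O)C(C)(C)C[C@H](O)C[C@@]3(C)O)C(=O)O/2)C(C)(C)C[C@H](O)C1 | target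

## Step count and risks

Total step count: 18. Longest linear sequence: 11 steps (steps 1, 2, 10, 11, 12, 13, 14, 15, 16, 17 and 18). The ring A branch (steps 1 to 5 and 7 to 9, then 18) is 9 steps, and step 6 is a one-step reagent branch.

**Step 8 (key step, the proposed new method).** The most likely failure is that fluoride cleaves the Si–O bond of the tether faster than the alkynyl group migrates. The tertiary alkoxide and the alkynylfluorosilane would then have to recombine, and any transfer between molecules would reach the open face of the ketone, so facial control would be lost. Turnover could also stall, because the hindered alkoxide has to activate the next silicon. The fallback uses known chemistry; it sets out from 16 and returns at 13. Sonogashira coupling of 16 with 7 (Pd(PPh3)4, CuI, i-Pr2NH) gives the silyl enyne F1. A peracid epoxidises its ring double bond to the 5,6-epoxide F2, as a mixture of the two faces. Aqueous HClO4 in THF then opens the epoxide by trans-diaxial attack of water into the chair with the C3 oxygen equatorial: the anti epoxide at C6 and the syn epoxide at C5, so that both should converge on the trans diol F3. Bu4NF finally removes both silyl groups to give 13. Its own risk is ionisation at the propargylic C6 under acid.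

**Step 16.** Poor control of the exocyclic double bond geometry in the E1cB elimination, or degradation of the polyenal by the silyl triflate (conjugate attack, oligomerisation), is the main concern. The aldehyde is an extended, α-branched polyenal and therefore only moderately electrophilic at the carbonyl carbon. The fallback sets out from 25 and 26 and returns at 29. Compound 27 is prepared separately from 26 (TBSOTf, Et3N) and isolated. BF3·OEt2 then mediates its vinylogous Mukaiyama aldol addition to 25 at −78 °C, and work-up gives the hydroxyalkyl butenolide F4. The diastereomers are separated if needed, and the alcohol is dehydrated by a stereospecific anti-elimination (PPh3, diethyl azodicarboxylate) to 29.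

**Step 18.** Protodestannylation or homocoupling of 14 may outrun a slow oxidative addition into the electron-poor bromide, and the ylidene or polyene double bonds may isomerise under palladium and light; the product carries seven conjugated multiple bonds and a tertiary allylic alcohol. The fallback sets out from 13 and returns at 31. Copper-catalysed protoboration of 13 (bis(pinacolato)diboron, CuCl, Xantphos, NaOt-Bu, MeOH) gives the (E)-alkenyl pinacol boronate F5, which is joined to 30 by Suzuki–Miyaura coupling (PdCl2(dppf), K3PO4, THF/H2O, 25 °C).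

**Step 10.** Competing 1,2-reduction of the enone, or incomplete O-sulfonylation of the hindered, tetrasubstituted enolate in the presence of the trialkylborane, would lower the yield of 16. The fallback sets out from 3 and returns at 16. Hydrogenation of the ring double bond (H2, Pd/C, EtOAc) gives the saturated ketone F6 as a mixture at the methyl-bearing carbon. Deprotonation with LiN(i-Pr)2 can occur only at that carbon, and PhNTf2 then gives 16.

## Further compounds

F1 | step 8 | tert-butyl(dimethyl){[(1R)-3,5,5-trimethyl-4-{[tri(propan-2-yl)silyl]ethynyl}cyclohex-3-en-1-yl]oxy}silane | CC1=C(C#C[Si](C(C)C)(C(C)C)C(C)C)C(C)(C)C[C@H](O[Si](C)(C)C(C)(C)C)C1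
F2 | step 8 | 5,6-epoxide of F1 (both faces), (4S)-4-[(tert-butyldimethylsilyl)oxy]-2,2,6-trimethyl-1-{[tri(propan-2-yl)silyl]ethynyl}-7-oxabicyclo[4.1.0]heptane | CC(C)[Si](C(C)C)(C(C)C)C#CC12OC2(C)C[C@@H](O[Si](C)(C)C(C)(C)C)CC1(C)C
F3 | step 8 | (1S,2R,4S)-4-[(tert-butyldimethylsilyl)oxy]-2,6,6-trimethyl-1-{[tri(propan-2-yl)silyl]ethynyl}cyclohexane-1,2-diol | CC(C)[Si](C#C[C@@]1(O)C(C)(C)C[C@H](O[Si](C)(C)C(C)(C)C)C[C@@]1(C)O)(C(C)C)C(C)C
F4 | step 16 | 3-bromo-5-[(2E,4E,6E,8E)-11-{(4R)-4-[(tert-butyldimethylsilyl)oxy]-2,6,6-trimethylcyclohex-1-en-1-yl}-1-hydroxy-2,9-dimethylundeca-2,4,6,8-tetraen-10-yn-1-yl]furan-2(5H)-one (diastereomers) | CC1=C(C#C/C(C)=C/C=C/C=C/C=C(C)/C(O)C2OC(=O)C(Br)=C2)C(C)(C)C[C@H](O[Si](C)(C)C(C)(C)C)C1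
F5 | step 18 | (1R,2R,4S)-2,6,6-trimethyl-1-[(E)-2-(4,4,5,5-tetramethyl-1,3,2-dioxaborolan-2-yl)ethenyl]cyclohexane-1,2,4-triol | CC1(C)OB(/C=C/[C@@]2(O)C(C)(C)C[C@H](O)C[C@@]2(C)O)OC1(C)C
F6 | step 10 | (4R)-4-[(tert-butyldimethylsilyl)oxy]-2,2,6-trimethylcyclohexan-1-one (both epimers at C6) | O=C1C(C)(C)C[C@H](O[Si](C)(C)C(C)(C)C)CC1C
A1 | alternative 1 | bridgehead-ethynyl endoperoxide, 1-ethynyl-6,8,8-trimethyl-2,3-dioxabicyclo[2.2.2]oct-5-ene (needed enantiomer drawn) | C#C[C@]12C(C)(C)C[C@H](OO1)C=C2C
A2 | alternative 1 | 1-ethynyl-2,6,6-trimethylcyclohexa-1,3-diene | C#CC1=C(C)C=CCC1(C)C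
A3 | alternative 2 | ylidenebutenolide carrying the triol ring and a dienyl silyl ether | CC(C)(C)[Si](C)(C)OC/C=C(C)/C=C1C=C(/C=C/[C@@]2(O)C(C)(C)C[C@H](O[Si](C)(C)C(C)(C)C)C[C@@]2(C)O)C(=O)O/1
A4 | alternative 2 | (Z)-β-iodo dienone carrying the triol ring and an allylic silyl ether | CC(C)(C)[Si](C)(C)OC/C=C(C)/CC(=O)/C=C(I)/C=C/[C@@]1(O)C(C)(C)C[C@H](O[Si](C)(C)C(C)(C)C)C[C@@]1(C)O
A5 | alternative 3 | persilylated target | CC1=C(C#C/C(C)=C/C=C/C=C/C=C(C)/C=C2C=C(/C=C/[C@@]3(O[Si](C)(C)C)C(C)(C)C[C@H](O[Si](C)(C)C(C)(C)C)C[C@@]3(C)O[Si](C)(C)C)C(=O)O/2)C(C)(C)C[C@H](O[Si](C)(C)C(C)(C)C)C1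
A6 | alternative 3 | 3-alkenylfuran-2(5H)-one carrying the silylated triol ring | O=C1OCC=C1/C=C/[C@@]2(O[Si](C)(C)C)C(C)(C)C[C@H](O[Si](C)(C)C(C)(C)C)C[C@@]2(C)O[Si](C)(C)C
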